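Retrosynthesis: the first cut is the aryl–CH2 bond at C7 of the benzene ring (ring A). It gives 7-bromo-3-methylene-2,3-dihydro-1-benzoxepine and a (stearoyloxy)methylzinc iodide. O1–C2 and C4=C5 of the oxepine (ring B) are then cut back to 5-bromosalicylaldehyde and a four-carbon allylic phosphonium salt, and the zinc reagent goes back to stearoyl chloride and formaldehyde.
Forward: ring B is closed on the ready-made ring A in one flask (O-alkylation, then intramolecular Wittig reaction). The C19 arm is made in two steps, and the two halves are joined in the last step.
Enabling feature: the CH2 carbon carries only hydrogen and the acyloxy oxygen, so its zinc derivative has no β-hydrogen and is held by a five-membered Zn–C–O–C=O chelate. C7 lies para to O1 and meta to C5, which is the position already brominated in the commercial aldehyde.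
Gain: the whole 19-carbon ester arm enters at its final oxidation level on the finished C3(=CH2)–C4=C5 diene. No benzylic alcohol, no protecting group and no free p-hydroxybenzyl ester (prone to p-quinone methide formation) appears anywhere.
Stereochemistry: the target has no stereocentre. Its only element, the cis C4=C5 bond, is enforced by the seven-membered ring at the Wittig closure.
Key step: step 5

Step 1
Reactants: 1 3-chloro-2-(chloromethyl)prop-1-ene; 2 triphenylphosphine
Product: 3 [2-(chloromethyl)prop-2-en-1-yl]triphenylphosphonium chloride
Conditions: 1 (3 equiv), 2 (1 equiv), toluene, 100 °C; precipitated salt filtered off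
Reagents that add atoms: none
Why: SN2 quaternisation of one allylic chloride (phosphonium salt formation) should stop at the mono-salt, because an excess of 1 is used and the product precipitates with a positive charge that retards a second substitution.

Step 2
Reactants: 3 [2-(chloromethyl)prop-2-en-1-yl]triphenylphosphonium chloride; 4 5-bromo-2-hydroxybenzaldehyde (5-bromosalicylaldehyde)
Product: 7 7-bromo-3-methylene-2,3-dihydro-1-benzoxepine, via ether phosphonium chloride 5 (not isolated), via allylic ylide 6 (not isolated)
Conditions: K2CO3 (1.0 equiv), 18-crown-6 (10 mol %), MeCN, 25 °C; then K2CO3 (2.0 equiv), MeCN (0.01 M), 80 °C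
Reagents that add atoms: none
Why: Williamson O-alkylation of the phenoxide at the allylic chloride is followed by an intramolecular Wittig reaction of the semistabilised allylic ylide with the ortho aldehyde (the known benzoxepine annulation of salicylaldehydes with ω-aryloxyalkylphosphonium salts); the seven-membered ring allows only the cis C4=C5 alkene and the 2-methylene unit is carried in unchanged.

Step 3
Reactants: 8 octadecanoyl chloride (stearoyl chloride)
Product: 9 chloromethyl octadecanoate
Conditions: (CH2O)n (1.1 equiv), ZnCl2 (2 mol %), neat, 80 °C
Reagents that add atoms: paraformaldehyde (as formaldehyde), C=O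
Why: Lewis-acid-catalysed addition of an acyl chloride across the C=O bond of formaldehyde is the standard entry to chloromethyl esters and needs nothing but the acid chloride function of 8.

Step 4
Reactants: 9 chloromethyl octadecanoate
Product: 10 iodomethyl octadecanoate
Conditions: NaI (1.5 equiv), acetone, 25 °C, dark
Reagents that add atoms: sodium iodide, [Na+].[I-]
Why: Finkelstein halide exchange at the activated O–CH2–Cl carbon is driven by precipitation of NaCl and supplies the weak C–I bond that zinc can enter under mild conditions.

Step 5
Reactants: 7 7-bromo-3-methylene-2,3-dihydro-1-benzoxepine; 10 iodomethyl octadecanoate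
Product: 12 (3-methylene-2,3-dihydro-1-benzoxepin-7-yl)methyl octadecanoate, via acyloxymethylzinc iodide 11 (not isolated)
Conditions: 10 (1.5 equiv), activated Zn dust (3 equiv), LiCl (1.5 equiv), THF, 15–25 °C, solution decanted from excess Zn; then 7 (1.0 equiv), Pd(OAc)2 (2 mol %), SPhos (4 mol %), THF, 25 °C
Reagents that add atoms: zinc dust, [Zn] (enters intermediate 11 only and leaves no atom in 12)
Why: Zinc inserts into the weak C–I bond of 10 to give 11, a primary alkylzinc iodide without β-hydrogen that is held by a five-membered Zn–C–O–C=O chelate; zerovalent palladium (formed from Pd(OAc)2 and SPhos by the zinc reagent) adds oxidatively to the C7–Br bond of 7, the acyloxymethyl group passes from zinc to divalent palladium, and reductive elimination forms the C7–CH2 bond. The closest known reaction type is the Negishi cross-coupling of aryl halides with functionalised primary alkylzinc iodides, (acyloxymethyl)zinc iodides included, where they serve as hydroxymethyl anion equivalents. No ring is closed and no stereocentre is formed, and the site is fixed by the bromine that 4 carries para to its oxygen. The step needs chemoselectivity for C–Br over the diene and the ester: the organozinc does not attack esters, transmetalation at 25 °C should outrun Heck-type insertion into the exocyclic methylene, and the s-trans-locked diene cannot chelate palladium. Because neither partner offers a β-hydrogen no palladium hydride arises, so the exocyclic C3=CH2 bond should not migrate into ring B, and the two-electron pathway avoids a free acyloxymethyl radical that would add to the diene. Should carboxylate α-elimination at palladium intervene, migratory insertion of the resulting methylidene into the Pd–aryl bond would give a benzylpalladium stearate that collapses to the same ester 12.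

Compound list
1 | 3-chloro-2-(chloromethyl)prop-1-ene | C=C(CCl)CCl | starting material
2 | triphenylphosphine | c1ccc(cc1)P(c1ccccc1)c1ccccc1 | starting material
3 | [2-(chloromethyl)prop-2-en-1-yl]triphenylphosphonium chloride | C=C(CCl)C[P+](c1ccccc1)(c1ccccc1)c1ccccc1.[Cl-] | intermediate
4 | 5-bromo-2-hydroxybenzaldehyde | O=Cc1cc(Br)ccc1O | starting material
5 | {2-[(4-bromo-2-formylphenoxy)methyl]prop-2-en-1-yl}triphenylphosphonium chloride | C=C(COc1ccc(Br)cc1C=O)C[P+](c1ccccc1)(c1ccccc1)c1ccccc1.[Cl-] | intermediate
6 | 5-bromo-2-{2-[(triphenylphosphoranylidene)methyl]prop-2-en-1-yloxy}benzaldehyde (allylic ylide) | C=C(COc1ccc(Br)cc1C=O)C=P(c1ccccc1)(c1ccccc1)c1ccccc1 | intermediate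
7 | 7-bromo-3-methylene-2,3-dihydro-1-benzoxepine | C=C1C=Cc2cc(Br)ccc2OC1 | intermediate
8 | octadecanoyl chloride | ClC(=O)CCCCCCCCCCCCCCCCC | starting material
9 | chloromethyl octadecanoate | ClCOC(=O)CCCCCCCCCCCCCCCCC | intermediate
10 | iodomethyl octadecanoate | ICOC(=O)CCCCCCCCCCCCCCCCC | intermediate
11 | [(octadecanoyloxy)methyl]zinc iodide | I[Zn]COC(=O)CCCCCCCCCCCCCCCCC | intermediate
12 | (3-methylene-2,3-dihydro-1-benzoxepin-7-yl)methyl octadecanoate | C=C1C=Cc2cc(COC(=O)CCCCCCCCCCCCCCCCC)ccc2OC1 | target

Total step count: 5. Longest linear sequence: 3 steps (1 → 2 → 5, or 3 → 4 → 5).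

Steps most likely to fail

1. Step 5. The chelated acyloxymethyl group may pass too slowly from zinc to palladium. The zinc reagent would then be lost by α-elimination or protonation, and Heck-type insertion of the arylpalladium species into the diene of a second molecule could take over. Fallback (from 7, back at 12): the carbon and the acyl group are brought in separately. Bromine–lithium exchange of 7 (n-BuLi, THF, −78 °C) should give (3-methylene-2,3-dihydro-1-benzoxepin-7-yl)lithium F1. Formylation of this with DMF leads to 3-methylene-2,3-dihydro-1-benzoxepine-7-carbaldehyde F2. Reduction (NaBH4, MeOH, 0 °C) should give (3-methylene-2,3-dihydro-1-benzoxepin-7-yl)methanol F3, and acylation with 8 (Et3N, DMAP, CH2Cl2, 0 °C) returns to 12.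

2. Step 2. A prototropic shift of the allylic phosphonium unit to its vinylic isomer before O-alkylation may occur, followed by Michael addition of the phenoxide and Wittig closure to a six-membered ring. Intermolecular Wittig reaction leading to oligomers is the second danger. Fallback (from 4, back at 7): ring B is closed as an enone with a stabilised, non-allylic ylide, and the methylene carbon is added afterwards. O-Alkylation of 4 with commercial 1-chloro-3-(triphenylphosphoranylidene)propan-2-one (K2CO3, catalytic NaI, DMF, 25 °C) should give 5-bromo-2-[2-oxo-3-(triphenylphosphoranylidene)propoxy]benzaldehyde F4. Intramolecular Wittig reaction (toluene, 0.01 M, 110 °C) should give 7-bromo-1-benzoxepin-3(2H)-one F5. Wittig methylenation (MePPh3Br, KOtBu, THF, 0 °C) then leads to 7.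

3. Step 4. The light- and moisture-sensitive iodomethyl ester may decompose on isolation by hydrolysis or disproportionation, which would starve the zinc insertion that follows. Fallback (from 8, back at 12): no halomethyl ester and no zinc insertion are used. Acylation of commercial (tributylstannyl)methanol with 8 (Et3N, DMAP, CH2Cl2, 0 °C) should give tributyl[(octadecanoyloxy)methyl]stannane F6. This storable nucleophile is joined with 7 by a Stille coupling (Pd(PPh3)4, dioxane, 90 °C) to give 12.

Further compounds
F1 | step 5 | (3-methylene-2,3-dihydro-1-benzoxepin-7-yl)lithium | [Li]c1ccc2OCC(=C)C=Cc2c1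
F2 | step 5 | 3-methylene-2,3-dihydro-1-benzoxepine-7-carbaldehyde | C=C1C=Cc2cc(C=O)ccc2OC1
F3 | step 5 | (3-methylene-2,3-dihydro-1-benzoxepin-7-yl)methanol | C=C1C=Cc2cc(CO)ccc2OC1
F4 | step 2 | 5-bromo-2-[2-oxo-3-(triphenylphosphoranylidene)propoxy]benzaldehyde | O=Cc1cc(Br)ccc1OCC(=O)C=P(c1ccccc1)(c1ccccc1)c1ccccc1
F5 | step 2 | 7-bromo-1-benzoxepin-3(2H)-one | O=C1C=Cc2cc(Br)ccc2OC1
F6 | step 4 | tributyl[(octadecanoyloxy)methyl]stannane | CCCC[Sn](CCCC)(CCCC)COC(=O)CCCCCCCCCCCCCCCCC
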